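## Plan

- **Cuts:** remove the late groups (O16-PMB, C2–C3 epoxide, C13=C14, acetates at O9 and O11). Open the lactone at O7–C19. Undo the ring expansion by cutting C4–C5 and re-joining C2–C7. Then cut C6–C7 (acetylide) and C2–C3 (vinyl).
- **Enabling feature:** the cyclohexenone ring (C1, C10–C14 with C15 and C20), C9–O, and C8 with its C17(C18)–C19 branch are the carbons of α-santonin. The ten-membered ring C1–C10 is santonin ring B (C1, C2, C7, C8, C9, C10) with C3–C6 inserted between C2 and C7. Its C2=C3 / C5=C6–C7–O array is the product pattern of a [3,3] shift of a 2-vinyl-7-alkynyl-7-ol.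
- **Forward order:** ring A is adjusted first. Ring B is then oxidised (C8=C9, C7=O, 8,9-diol), and C3–C4 and C5–C6–C16 are attached. Ring B is enlarged from six to ten members, the γ-lactone O7–C19 is closed, and the epoxide is made second to last.
- **Stereochemistry in the decalin:** C1 comes from santonin and directs α-face delivery, which sets C10 and C11 and re-makes C8 and C9 by osmylation.
- **Stereochemistry after the expansion:** C17 comes from santonin and is inverted by equilibration in the new lactone. C7 comes from a chelate-controlled reduction. C2 and C3 come from peripheral epoxidation of the E alkene.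

Key step: step 18

Remark: briarane numbers are used for all intermediates. Ring A is C1, C10–C14. Ring B is C1, C2, C7–C10. C15 sits on C1, C20 on C11, and the side chain C17(C18)–C19 on C8. β is the face of C15.

Assumption: the carbinol carbon C3 of aldol 19 is left unassigned, because it becomes sp2 in step 15.

## Route

Step 1
Reactants: 1 (−)-α-santonin
Product: 2 13,14-dihydro-α-santonin
Conditions: H2 (1 atm), RhCl(PPh3)3 (cat.), PhMe–EtOH, rt
Reagents that add atoms: none
Why: Homogeneous hydrogenation with Wilkinson's catalyst should saturate only the disubstituted C13=C14 bond of the cross-conjugated dienone and leave the tetrasubstituted C10=C11 enone and the lactone untouched; no stereocentre is formed.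

Step 2
Reactants: 2 13,14-dihydro-α-santonin
Product: 3 10αH-12-(triethylsilyloxy)-11-ene 9α,19-lactone
Conditions: Et3SiH, RhCl(PPh3)3 (cat.), PhMe, 70 °C
Reagents that add atoms: triethylsilane CC[SiH](CC)CC
Why: Rhodium-catalysed 1,4-hydrosilylation of the enone should deliver hydride to C10 from the α face, opposite the angular methyl C15, which sets the trans ring fusion (H-10α) and fixes the enol ether at C11=C12, a regiochemistry that enolisation of the saturated ketone would not secure.

Step 3
Reactants: 3 10αH-12-(triethylsilyloxy)-11-ene 9α,19-lactone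
Product: 4 11α-(triethylsilyloxy)-11β-methyl-12-oxo 9α,19-lactone
Conditions: mCPBA, NaHCO3, CH2Cl2, −20 → 0 °C
Reagents that add atoms: mCPBA O=C(OO)c1cccc(Cl)c1
Why: In this Rubottom oxidation the peracid should attack the electron-rich C11=C12 bond from the α face because axial C15 covers the β face, and opening with silyl shift to the new oxygen gives O11 α and C20 β already protected.

Step 4
Reactants: 4 11α-(triethylsilyloxy)-11β-methyl-12-oxo 9α,19-lactone
Product: 5 12,12-ethylenedioxy derivative of 4
Conditions: TMSOCH2CH2OTMS, TMSOTf (cat.), CH2Cl2, −78 → −20 °C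
Reagents that add atoms: 1,2-bis(trimethylsilyloxy)ethane C[Si](C)(C)OCCO[Si](C)(C)C
Why: Aprotic ketalisation with the bis-silyl glycol ether masks the C12 ketone, which is open on its C13 side, without cleaving the silyl ether or touching the lactone.

Step 5
Reactants: 5 12,12-ethylenedioxy derivative of 4
Product: 6 9α,19-diol
Conditions: LiAlH4, THF, 0 °C; Rochelle salt work-up
Reagents that add atoms: none
Why: Hydride reduction of the γ-lactone to the 1,4-diol frees O9 and brings C19 to the alcohol level, while the low temperature and the aluminium alkoxides should prevent silyl migration from O11 to the nearby O9; no stereocentre changes.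

Step 6
Reactants: 6 9α,19-diol
Product: 7 19-O-TBS ether of 6
Conditions: TBSCl, imidazole, CH2Cl2, 0 °C
Reagents that add atoms: tert-butyldimethylsilyl chloride CC(C)(C)[Si](C)(C)Cl
Why: In this selective silylation the primary C19 hydroxyl reacts far faster than the secondary C9 hydroxyl, which is crowded by the peri silyloxy group on C11.

Step 7
Reactants: 7 19-O-TBS ether of 6
Product: 8 9-ketone
Conditions: Dess–Martin periodinane, NaHCO3, CH2Cl2, rt
Reagents that add atoms: none
Why: Dess–Martin oxidation converts the hindered secondary alcohol to the ketone under buffered conditions that spare ketal and silyl ethers.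

Step 8
Reactants: 8 9-ketone
Product: 10 8-en-9-yl triflate, via potassium enolate 9 (not isolated)
Conditions: KHMDS, THF, −78 °C; then PhNTf2
Reagents that add atoms: N-phenylbis(trifluoromethanesulfonimide) O=S(=O)(N(c1ccccc1)S(=O)(=O)C(F)(F)F)C(F)(F)F
Why: In this kinetic enolisation and O-sulfonylation (enol triflate synthesis) C10–H lies between the quaternary carbons C1 and C11 and is out of reach of the bulky amide, so only the axial C8–H should be removed and the double bond is placed at C8=C9.

Step 9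
Reactants: 10 8-en-9-yl triflate
Product: 11 8-ene (C8=C9–H)
Conditions: Pd(OAc)2 (cat.), PPh3, HCO2H, n-Bu3N, DMF, 60 °C
Reagents that add atoms: none
Why: Palladium-catalysed formate hydrogenolysis of the vinyl triflate replaces OTf by H and leaves the alkene in a defined position, with the neighbouring stereocentre C17 untouched.

Step 10
Reactants: 11 8-ene (C8=C9–H)
Product: 12 8-en-7-one
Conditions: Rh2(cap)4 (cat.), t-BuOOH (70 % aq.), K2CO3, CH2Cl2, rt
Reagents that add atoms: tert-butyl hydroperoxide CC(C)(C)OO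
Why: In this dirhodium-catalysed allylic oxidation the electrophilic peroxyl radical should abstract hydrogen from the C7 methylene, because C10–H is buried and deactivated by O11 and C17–H is deactivated by O19, and the allyl radical is then oxygenated at its open terminus C7 rather than at the shielded C9.

Step 11
Reactants: 12 8-en-7-one
Product: 13 8α,9α-dihydroxy-7-one
Conditions: OsO4 (cat.), NMO, citric acid, t-BuOH–acetone–H2O, rt
Reagents that add atoms: osmium tetroxide (catalytic oxygen carrier) O=[Os](=O)(=O)=O; N-methylmorpholine N-oxide C[N+]1([O-])CCOCC1; water O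
Why: In this Upjohn dihydroxylation (citric acid variant for electron-poor alkenes) osmium tetroxide should add to the α face because the axial methyls C15 and C20 close the β face at C9, which sets 8α-OH and 9α-OH with H-9β and the side chain 8β, as C8 and C9 of the target require.

Step 12
Reactants: 13 8α,9α-dihydroxy-7-one
Product: 14 8α,9α-O-isopropylidene-7-one
Conditions: Me2C(OMe)2, PPTS, CH2Cl2, rt
Reagents that add atoms: 2,2-dimethoxypropane COC(C)(C)OC
Why: Acid-catalysed transketalisation ties the cis diol into a dioxolane, which blocks retro-aldol and α-ketol pathways in the basic steps ahead and leaves C2 as the only enolisable position.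

Step 13
Reactants: 15 ethyl vinyl ether
Product: 17 (phenylselanyl)acetaldehyde, via chloro ether 16 (not isolated)
Conditions: PhSeCl, CH2Cl2, −78 °C; then aq. NaHCO3, rt
Reagents that add atoms: benzeneselenenyl chloride Cl[Se]c1ccccc1; water O
Why: Markovnikov selenenylation of the enol ether followed by hydrolysis of the α-chloro ether gives the two-carbon vinyl cation equivalent.

Step 14
Reactants: 14 8α,9α-O-isopropylidene-7-one; 17 (phenylselanyl)acetaldehyde
Product: 19 2α-[1-hydroxy-2-(phenylselanyl)ethyl]-7-one, via lithium enolate 18 (not isolated)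
Conditions: LDA, THF, −78 °C; then 17; AcOH quench at −78 °C
Reagents that add atoms: 17 (phenylselanyl)acetaldehyde O=CC[Se]c1ccccc1
Why: In this directed aldol addition C8 is fully substituted, so only C2 can be enolised, and the small aldehyde should be taken up at this neopentyl carbon along the axial α trajectory anti to C15; both new centres are erased or equilibrated in step 15.

Step 15
Reactants: 19 2α-[1-hydroxy-2-(phenylselanyl)ethyl]-7-one
Product: 21 2β-vinyl-7-one, via axial vinyl ketone 20 (not isolated)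
Conditions: MsCl, Et3N, CH2Cl2, 0 °C; then DBU (0.2 equiv), rt
Reagents that add atoms: none
Why: Activation of the hydroxyl group triggers the β-hydroxy selenide elimination to the vinyl group (enolate vinylation), and the amidine then equilibrates the doubly activated C2–H, where reprotonation at C2 is faster than at C4, to the equatorial 2β isomer that is free of the 1,3-diaxial contact with O8.

Step 16
Reactants: 22 propargyl alcohol
Product: 24 4-methoxybenzyl propargyl ether, via sodium alkoxide 23 (not isolated)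
Conditions: NaH, THF, 0 °C; then PMBCl, n-Bu4NI (cat.), rt
Reagents that add atoms: 4-methoxybenzyl chloride COc1ccc(CCl)cc1
Why: Williamson ether synthesis gives the C5–C6–C16 unit with an O16 group that survives base, fluoride and mild acid and leaves oxidatively at the end.

Step 17
Reactants: 21 2β-vinyl-7-one; 24 4-methoxybenzyl propargyl ether
Product: 27 2β-vinyl-7α-alkynyl-7β-ol, via lithium acetylide 25 (not isolated), via cerium acetylide 26 (not isolated)
Conditions: 24, n-BuLi, THF, −78 °C; CeCl3, −78 °C; then 21; aq. NH4Cl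
Reagents that add atoms: 24 4-methoxybenzyl propargyl ether C#CCOCc1ccc(OC)cc1
Why: The organocerium 1,2-addition suppresses enolisation of the acidic C2–H, and because the axial β approach to C7 is blocked by the 1,3-diaxial methyl C15 the acetylide should enter equatorially from the α face, giving the axial 7β-alcohol with the alkynyl group trans-diequatorial to the vinyl group.

Step 18
Reactants: 27 2β-vinyl-7α-alkynyl-7β-ol
Product: 30 ten-membered 2E-5(ring-cis)-dien-7-one, via potassium alkoxide 28 (not isolated), via potassium allenolate 29 (not isolated)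
Conditions: KH, 18-crown-6, THF, 0 → 40 °C; then AcOH–THF, −78 °C
Reagents that add atoms: none
Why: Deprotonation gives alkoxide 28, whose oxyanion weakens the C2–C7 σ bond, and a concerted [3,3] shift across C4=C3–C2–C7–C6≡C5 forms C4–C5 and breaks C2–C7 to give the ring allenolate 29, which the cold acid quench protonates at C6 (anionic acetylenic oxy-Cope rearrangement, the reaction type known for 1-alkynyl-2-vinylcycloalkanols going to cyclodecadienones). The ten-membered ring C1–C10 arises by a four-atom pericyclic expansion of ring B and not by an end-to-end closure, so no dilution is needed. No stereocentre is created: C2 and C7 become sp2, and C1, C8–C11 and C17 are spectators. The E geometry at C2=C3 needs the 2β-vinyl and 7α-alkynyl groups trans-diequatorial, because only the vinyl rotamer with C4 below the ring and antiperiplanar to C1 can reach C5, and the rigid trans-decalin chair enforces this rotamer. The ring-cis geometry at C5=C6 (C4 and C7 on the same side; CIP E, since C16 outranks C4) follows because the enolate lobe at C6 lies in the C4–C5–C16 plane and only its outer side, syn to C16, is open to the proton; this is also the less strained isomer. The competing retro-addition of 28 to ketone 21 and acetylide should be outrun thanks to the crown-separated potassium ion pair and to the strain released on cleavage of C2–C7 (the 1,3-diaxial O7/C15 contact and the crowding between the fully substituted carbons C1 and C8), while the buffered cold quench keeps the skipped diene from drifting into conjugation.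

Step 19
Reactants: 30 ten-membered 2E-5(ring-cis)-dien-7-one
Product: 31 7-alcohol with the C7 configuration of the target
Conditions: Zn(BH4)2, Et2O, −30 → 0 °C
Reagents that add atoms: none
Why: In this chelation-controlled 1,2-reduction (Cram chelate model) zinc should bridge the C7 carbonyl oxygen and the acetonide oxygen O8, which turns the carbonyl syn to C8–O, and hydride then arrives from the outer face of the ring, placing H-7 trans to O8 on the future lactone ring.

Step 20
Reactants: 31 7-alcohol with the C7 configuration of the target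
Product: 32 7,11,19-triol
Conditions: TBAF, THF, rt → 40 °C
Reagents that add atoms: none
Why: Fluoride desilylation removes the primary TBS and the tertiary TES ether in one operation, while acetonide, ketal and PMB ether are inert.

Step 21
Reactants: 32 7,11,19-triol
Product: 34 17-epi γ-lactone (O7–C19), via lactol 33 (not isolated)
Conditions: TEMPO (cat.), PhI(OAc)2, CH2Cl2, rt
Reagents that add atoms: none
Why: In this TEMPO/PhI(OAc)2 oxidative lactonisation of a 1,4-diol the oxoammonium salt oxidises the primary C19 alcohol first, O7 traps the aldehyde as lactol 33, and this is oxidised on to the lactone, so C7 is retained and the crowded allylic and tertiary hydroxyls are spared.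

Step 22
Reactants: 34 17-epi γ-lactone (O7–C19)
Product: 35 γ-lactone with the C17 configuration of the target
Conditions: DBU, PhMe, 80 °C
Reagents that add atoms: none
Why: In this thermodynamic epimerisation α to the lactone carbonyl the C18 methyl moves from the side of the bulky ring carbon C9 (34) to the side of O8 (35), and with so weak a base the enolate should be reprotonated within the ion pair much faster than it can expel the alkoxide O8.

Step 23
Reactants: 35 γ-lactone with the C17 configuration of the target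
Product: 36 11-hydroxy-12-ketone
Conditions: PPTS, acetone–H2O (10:1), 56 °C
Reagents that add atoms: water O
Why: Acid-catalysed ketal hydrolysis frees C12, while the 8,9-acetonide is held in place by mass action in acetone.

Step 24
Reactants: 36 11-hydroxy-12-ketone
Product: 37 11-acetate
Conditions: Ac2O, DMAP, Et3N, CH2Cl2, 40 °C
Reagents that add atoms: acetic anhydride CC(=O)OC(C)=O
Why: DMAP-catalysed acylation esterifies the tertiary α-ketol hydroxyl, the only free hydroxyl at this stage because O8 and O9 are still in the acetonide.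

Step 25
Reactants: 37 11-acetate
Product: 39 13-en-12-one, via silyl enol ether 38 (not isolated)
Conditions: TMSOTf (1.2 equiv), Et3N, CH2Cl2, −20 °C; concentrate; Pd(OAc)2, MeCN, rt
Reagents that add atoms: none
Why: In this Saegusa–Ito oxidation C11 is quaternary, so the ketone can enolise only toward C13 and the double bond must form at C13=C14, and the limited amount of silyl triflate at low temperature should leave the lactone untouched.

Step 26
Reactants: 39 13-en-12-one
Product: 40 8,9-diol
Conditions: AcOH–H2O (4:1), 45 °C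
Reagents that add atoms: none
Why: Acetal hydrolysis is carried out before the epoxide exists, so no acid-labile oxirane and no transannular opening by O9 has to be considered.

Step 27
Reactants: 40 8,9-diol
Product: 41 9,11-diacetate with free 8-OH
Conditions: Ac2O, pyridine, DMAP (cat.), CH2Cl2, 0 °C → rt
Reagents that add atoms: acetic anhydride CC(=O)OC(C)=O
Why: In this selective acylation the secondary C9 hydroxyl reacts under mild conditions, whereas the tertiary C8 hydroxyl, flanked by three branched carbons, stays free.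

Step 28
Reactants: 41 9,11-diacetate with free 8-OH
Product: 42 2,3-epoxide (O16-PMB ether of the target)
Conditions: mCPBA (1.05 equiv), NaHCO3, CH2Cl2, −20 → 0 °C
Reagents that add atoms: mCPBA O=C(OO)c1cccc(Cl)c1
Why: In this Prilezhaev epoxidation the strained E-C2=C3 bond is the only nucleophilic alkene (C13=C14 is an enone and C5=C6 is deactivated by the allylic O7-acyl and O16-ether groups), and it stands perpendicular to the ring with the face once bonded to C7 turned inward, so the peracid should add to the outer face and set C2 and C3 together as the trans epoxide of the target.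

Step 29
Reactants: 42 2,3-epoxide (O16-PMB ether of the target)
Product: 43 CNP0155754.2
Conditions: DDQ, CH2Cl2–pH 7 buffer, 0 °C
Reagents that add atoms: none
Why: Oxidative PMB cleavage with DDQ under buffered conditions frees the C16 alcohol without acid or base, so epoxide, acetates, lactone and enone are preserved.

## Compound list

1 | (−)-α-santonin | C[C@H]1[C@@H]2CC[C@]3(C=CC(=O)C(=C3[C@H]2OC1=O)C)C | starting material
2 | 13,14-dihydro-α-santonin (C10=C11–C12=O enone, 9α,19-lactone) | C[C@H]1[C@@H]2CC[C@]3(CCC(=O)C(=C3[C@H]2OC1=O)C)C | intermediate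
3 | 10αH-12-(triethylsilyloxy)-11-ene 9α,19-lactone (trans-decalin) | O=C1O[C@@H]2[C@@H]3[C@](C)(CCC(O[Si](CC)(CC)CC)=C3C)CC[C@H]2[C@@H]1C | intermediate
4 | 11α-(triethylsilyloxy)-11β-methyl-12-oxo 9α,19-lactone | O=C1O[C@@H]2[C@@H]3[C@](C)(CCC(=O)[C@@]3(C)O[Si](CC)(CC)CC)CC[C@H]2[C@@H]1C | intermediate
5 | 12,12-ethylenedioxy derivative of 4 | O=C1O[C@@H]2[C@@H]3[C@](C)(CCC4(OCCO4)[C@@]3(C)O[Si](CC)(CC)CC)CC[C@H]2[C@@H]1C | intermediate
6 | 9α,19-diol (H-8α, C17 as in santonin) | O[C@@H]1[C@@H]2[C@](C)(CCC3(OCCO3)[C@@]2(C)O[Si](CC)(CC)CC)CC[C@H]1[C@H](C)CO | intermediate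
7 | 19-O-TBS ether of 6 | O[C@@H]1[C@@H]2[C@](C)(CCC3(OCCO3)[C@@]2(C)O[Si](CC)(CC)CC)CC[C@H]1[C@H](C)CO[Si](C)(C)C(C)(C)C | intermediate
8 | 9-ketone | O=C1[C@@H]2[C@](C)(CCC3(OCCO3)[C@@]2(C)O[Si](CC)(CC)CC)CC[C@H]1[C@H](C)CO[Si](C)(C)C(C)(C)C | intermediate
9 | potassium C8=C9 enolate of 8 | C1(=C([O-])[C@@H]2[C@](C)(CCC3(OCCO3)[C@@]2(C)O[Si](CC)(CC)CC)CC1)[C@H](C)CO[Si](C)(C)C(C)(C)C.[K+] | intermediate (not isolated)
10 | 8-en-9-yl triflate | C1(=C(OS(=O)(=O)C(F)(F)F)[C@@H]2[C@](C)(CCC3(OCCO3)[C@@]2(C)O[Si](CC)(CC)CC)CC1)[C@H](C)CO[Si](C)(C)C(C)(C)C | intermediate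
11 | 8-ene (C8=C9–H) | C1(=C[C@@H]2[C@](C)(CCC3(OCCO3)[C@@]2(C)O[Si](CC)(CC)CC)CC1)[C@H](C)CO[Si](C)(C)C(C)(C)C | intermediate
12 | 8-en-7-one | C1(=C[C@@H]2[C@](C)(CCC3(OCCO3)[C@@]2(C)O[Si](CC)(CC)CC)CC1=O)[C@H](C)CO[Si](C)(C)C(C)(C)C | intermediate
13 | 8α,9α-dihydroxy-7-one (side chain 8β, H-9β) | O[C@@H]1[C@@H]2[C@](C)(CCC3(OCCO3)[C@@]2(C)O[Si](CC)(CC)CC)CC(=O)[C@@]1(O)[C@H](C)CO[Si](C)(C)C(C)(C)C | intermediate
14 | 8α,9α-O-isopropylidene-7-one | CC1(C)O[C@@H]2[C@@H]3[C@](C)(CCC4(OCCO4)[C@@]3(C)O[Si](CC)(CC)CC)CC(=O)[C@@]2(O1)[C@H](C)CO[Si](C)(C)C(C)(C)C | intermediate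
15 | ethyl vinyl ether | C=COCC | starting material
16 | 1-chloro-1-ethoxy-2-(phenylselanyl)ethane | CCOC(Cl)C[Se]c1ccccc1 | intermediate (not isolated)
17 | (phenylselanyl)acetaldehyde | O=CC[Se]c1ccccc1 | intermediate
18 | lithium C2=C7 enolate of 14 | CC1(C)O[C@@H]2[C@@H]3[C@](C)(CCC4(OCCO4)[C@@]3(C)O[Si](CC)(CC)CC)C=C([O-])[C@@]2(O1)[C@H](C)CO[Si](C)(C)C(C)(C)C.[Li+] | intermediate (not isolated)
19 | 2α-[1-hydroxy-2-(phenylselanyl)ethyl]-7-one (carbinol C3 unassigned) | CC1(C)O[C@@H]2[C@@H]3[C@](C)(CCC4(OCCO4)[C@@]3(C)O[Si](CC)(CC)CC)[C@H](C(O)C[Se]c4ccccc4)C(=O)[C@@]2(O1)[C@H](C)CO[Si](C)(C)C(C)(C)C | intermediate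
20 | 2α-vinyl-7-one (axial vinyl) | CC1(C)O[C@@H]2[C@@H]3[C@](C)(CCC4(OCCO4)[C@@]3(C)O[Si](CC)(CC)CC)[C@H](C=C)C(=O)[C@@]2(O1)[C@H](C)CO[Si](C)(C)C(C)(C)C | intermediate (not isolated)
21 | 2β-vinyl-7-one (equatorial vinyl) | CC1(C)O[C@@H]2[C@@H]3[C@](C)(CCC4(OCCO4)[C@@]3(C)O[Si](CC)(CC)CC)[C@@H](C=C)C(=O)[C@@]2(O1)[C@H](C)CO[Si](C)(C)C(C)(C)C | intermediate
22 | propargyl alcohol | C#CCO | starting material
23 | sodium prop-2-yn-1-olate | C#CC[O-].[Na+] | intermediate (not isolated)
24 | 4-methoxybenzyl propargyl ether | C#CCOCc1ccc(OC)cc1 | intermediate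
25 | lithium acetylide of 24 | [Li+].[C-]#CCOCc1ccc(OC)cc1 | intermediate (not isolated)
26 | dichlorocerium acetylide of 24 | Cl[Ce](Cl)C#CCOCc1ccc(OC)cc1 | intermediate (not isolated)
27 | 2β-vinyl-7α-[3-(4-methoxybenzyloxy)prop-1-ynyl]-7β-ol (rearrangement precursor) | CC1(C)O[C@@H]2[C@@H]3[C@](C)(CCC4(OCCO4)[C@@]3(C)O[Si](CC)(CC)CC)[C@@H](C=C)[C@](O)(C#CCOCc4ccc(OC)cc4)[C@@]2(O1)[C@H](C)CO[Si](C)(C)C(C)(C)C | intermediate
28 | potassium 7-alkoxide of 27 | CC1(C)O[C@@H]2[C@@H]3[C@](C)(CCC4(OCCO4)[C@@]3(C)O[Si](CC)(CC)CC)[C@@H](C=C)[C@]([O-])(C#CCOCc4ccc(OC)cc4)[C@@]2(O1)[C@H](C)CO[Si](C)(C)C(C)(C)C.[K+] | intermediate (not isolated)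
29 | potassium ring allenolate (C5=C6=C7–O−, E-C2=C3) | CC1(C)O[C@@H]2[C@@H]3[C@](C)(CCC4(OCCO4)[C@@]3(C)O[Si](CC)(CC)CC)/C=C/CC(COCc4ccc(OC)cc4)=C=C([O-])[C@@]2(O1)[C@H](C)CO[Si](C)(C)C(C)(C)C.[K+] | intermediate (not isolated)
30 | ten-membered dien-7-one (E-C2=C3, ring-cis C5=C6 bearing CH2OPMB) | CC1(C)O[C@@H]2[C@@H]3[C@](C)(CCC4(OCCO4)[C@@]3(C)O[Si](CC)(CC)CC)/C=C/C/C(COCc4ccc(OC)cc4)=C\C(=O)[C@@]2(O1)[C@H](C)CO[Si](C)(C)C(C)(C)C | intermediate
31 | 7-alcohol (C7 as in the target) | CC1(C)O[C@@H]2[C@@H]3[C@](C)(CCC4(OCCO4)[C@@]3(C)O[Si](CC)(CC)CC)/C=C/C/C(COCc4ccc(OC)cc4)=C\[C@H](O)[C@@]2(O1)[C@H](C)CO[Si](C)(C)C(C)(C)C | intermediate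
32 | 7,11,19-triol | CC1(C)O[C@@H]2[C@@H]3[C@](C)(CCC4(OCCO4)[C@@]3(C)O)/C=C/C/C(COCc4ccc(OC)cc4)=C\[C@H](O)[C@@]2(O1)[C@H](C)CO | intermediate
33 | O7–C19 lactol (anomeric centre unassigned) | CC1(C)O[C@@H]2[C@@H]3[C@](C)(CCC4(OCCO4)[C@@]3(C)O)/C=C/C/C(COCc4ccc(OC)cc4)=C\[C@@H]4OC(O)[C@@H](C)[C@]42O1 | intermediate (not isolated)
34 | 17-epi γ-lactone (C18 cis to C9) | CC1(C)O[C@@H]2[C@@H]3[C@](C)(CCC4(OCCO4)[C@@]3(C)O)/C=C/C/C(COCc4ccc(OC)cc4)=C\[C@@H]4OC(=O)[C@@H](C)[C@]42O1 | intermediate
35 | γ-lactone with natural C17 (C18 cis to O8) | CC1(C)O[C@@H]2[C@@H]3[C@](C)(CCC4(OCCO4)[C@@]3(C)O)/C=C/C/C(COCc4ccc(OC)cc4)=C\[C@@H]4OC(=O)[C@H](C)[C@]42O1 | intermediate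
36 | 11-hydroxy-12-ketone | CC1(C)O[C@@H]2[C@@H]3[C@](C)(CCC(=O)[C@@]3(C)O)/C=C/C/C(COCc4ccc(OC)cc4)=C\[C@@H]4OC(=O)[C@H](C)[C@]42O1 | intermediate
37 | 11-acetate | CC1(C)O[C@@H]2[C@@H]3[C@](C)(CCC(=O)[C@@]3(C)OC(C)=O)/C=C/C/C(COCc4ccc(OC)cc4)=C\[C@@H]4OC(=O)[C@H](C)[C@]42O1 | intermediate
38 | 12-(trimethylsilyloxy)-12-ene | CC1(C)O[C@@H]2[C@@H]3[C@](C)(CC=C(O[Si](C)(C)C)[C@@]3(C)OC(C)=O)/C=C/C/C(COCc4ccc(OC)cc4)=C\[C@@H]4OC(=O)[C@H](C)[C@]42O1 | intermediate (not isolated)
39 | 13-en-12-one | CC1(C)O[C@@H]2[C@@H]3[C@](C)(C=CC(=O)[C@@]3(C)OC(C)=O)/C=C/C/C(COCc4ccc(OC)cc4)=C\[C@@H]4OC(=O)[C@H](C)[C@]42O1 | intermediate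
40 | 8,9-diol | O[C@@H]1[C@@H]2[C@](C)(C=CC(=O)[C@@]2(C)OC(C)=O)/C=C/C/C(COCc3ccc(OC)cc3)=C\[C@@H]3OC(=O)[C@H](C)[C@]31O | intermediate
41 | 9,11-diacetate with free 8-OH | CC(=O)O[C@@H]1[C@@H]2[C@](C)(C=CC(=O)[C@@]2(C)OC(C)=O)/C=C/C/C(COCc3ccc(OC)cc3)=C\[C@@H]3OC(=O)[C@H](C)[C@]31O | intermediate
42 | 2,3-epoxide, O16-PMB ether of the target | CC(=O)O[C@@H]1[C@@H]2[C@](C)(C=CC(=O)[C@@]2(C)OC(C)=O)[C@H]2O[C@@H]2C/C(COCc2ccc(OC)cc2)=C\[C@@H]2OC(=O)[C@H](C)[C@]21O | intermediate
43 | CNP0155754.2 | CC(=O)O[C@@H]1[C@@H]2[C@](C)(C=CC(=O)[C@@]2(C)OC(C)=O)[C@H]2O[C@@H]2C/C(CO)=C\[C@@H]2OC(=O)[C@H](C)[C@]21O | target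

## Step count and main risks

Total step count: 29.
Longest linear sequence: 27 (steps 1–12, 14, 15 and 17–29, from α-santonin).

**Step 18 (key step).** The propargylic alkoxide may fragment back to ketone and acetylide faster than it rearranges. Excess base may also move the skipped diene of the product enolate into conjugation. The fallback sets out from 27 and keeps the same [3,3] shift, but without any alkoxide.
- Silylation (TMSOTf, 2,6-lutidine) gives the 7-O-trimethylsilyl ether F1.
- Heating without base (o-dichlorobenzene, about 190 °C, the thermal siloxy variant of the acetylenic oxy-Cope rearrangement) should give the ring siloxyallene F2.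
- Buffered hydrolysis (citric acid, aqueous THF) protonates C6 and comes back to the route at 30.

**Step 10.** Hydrogen abstraction may occur at C10 or C17 instead of C7, or oxygen may be delivered to the C9 end of the allyl radical. The fallback sets out from 11 and brings the oxygen in through an epoxide instead of a C–H abstraction.
- mCPBA should give the 8α,9α-epoxide F3.
- Aluminium isopropoxide in hot toluene should open the tertiary C8–O bond with loss of a C7 hydrogen, giving the 9α-hydroxy-7-ene F4.
- Hydroxyl-directed osmylation (OsO4·TMEDA) should give the 7α,8α,9α-triol F5.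
- One equivalent of Dess–Martin periodinane should oxidise the less hindered C7 hydroxyl, which comes back to the route at 13.

**Step 19.** Facial selectivity will be poor or reversed if the zinc chelate does not form and the carbonyl reacts from the conformer in which O7 and O8 are anti. The fallback sets out from 30 and accepts that sense of attack.
- Luche reduction (NaBH4, CeCl3, MeOH) should give the 7-epi alcohol F6.
- Mitsunobu inversion (4-nitrobenzoic acid, DIAD, PPh3) should give the 7-(4-nitrobenzoate) F7 with the C7 configuration of the target.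
- Methanolysis (K2CO3, MeOH) comes back to the route at 31.

## Further compounds

F1 | step 18 | 7-O-trimethylsilyl ether of 27 | CC1(C)O[C@@H]2[C@@H]3[C@](C)(CCC4(OCCO4)[C@@]3(C)O[Si](CC)(CC)CC)[C@@H](C=C)[C@](O[Si](C)(C)C)(C#CCOCc4ccc(OC)cc4)[C@@]2(O1)[C@H](C)CO[Si](C)(C)C(C)(C)C
F2 | step 18 | ring siloxyallene (C5=C6=C7–OTMS, E-C2=C3) | CC1(C)O[C@@H]2[C@@H]3[C@](C)(CCC4(OCCO4)[C@@]3(C)O[Si](CC)(CC)CC)/C=C/CC(COCc4ccc(OC)cc4)=C=C(O[Si](C)(C)C)[C@@]2(O1)[C@H](C)CO[Si](C)(C)C(C)(C)C
F3 | step 10 | 8α,9α-epoxide of 11 | O1[C@@H]2[C@@H]3[C@](C)(CCC4(OCCO4)[C@@]3(C)O[Si](CC)(CC)CC)CC[C@@]21[C@H](C)CO[Si](C)(C)C(C)(C)C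
F4 | step 10 | 9α-hydroxy-7-ene | O[C@@H]1[C@@H]2[C@](C)(CCC3(OCCO3)[C@@]2(C)O[Si](CC)(CC)CC)CC=C1[C@H](C)CO[Si](C)(C)C(C)(C)C
F5 | step 10 | 7α,8α,9α-triol | O[C@@H]1[C@@H]2[C@](C)(CCC3(OCCO3)[C@@]2(C)O[Si](CC)(CC)CC)C[C@H](O)[C@@]1(O)[C@H](C)CO[Si](C)(C)C(C)(C)C
F6 | step 19 | 7-epi alcohol (C7 epimer of 31) | CC1(C)O[C@@H]2[C@@H]3[C@](C)(CCC4(OCCO4)[C@@]3(C)O[Si](CC)(CC)CC)/C=C/C/C(COCc4ccc(OC)cc4)=C\[C@@H](O)[C@@]2(O1)[C@H](C)CO[Si](C)(C)C(C)(C)C
F7 | step 19 | 7-(4-nitrobenzoate) of 31 | CC1(C)O[C@@H]2[C@@H]3[C@](C)(CCC4(OCCO4)[C@@]3(C)O[Si](CC)(CC)CC)/C=C/C/C(COCc4ccc(OC)cc4)=C\[C@H](OC(=O)c4ccc(cc4)[N+](=O)[O-])[C@@]2(O1)[C@H](C)CO[Si](C)(C)C(C)(C)C
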